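The alpha run stood flat near 89.8 % target from its first reading at 4.00 min, so, as read, the enzyme there averaged no less than 349 min⁻¹ over those minutes, counted in rounds of the making step per enzyme.

| flask | starting material | free enzyme | temperature | remark | time |
|---|---|---|---|---|---|
| alpha | 5.0 × 10⁻⁴ M | 0.32 µM | 30 °C | run made earlier |  |
| theta | 5.0 × 10⁻⁴ M | 0.51 µM | 52 °C | run made earlier |  |
| zeta | 7.5 × 10⁻⁴ M | 0.23 µM | 30 °C | run made earlier |  |
| east | 5.0 × 10⁻⁴ M | 0.23 µM | 40 °C |  | 8.0 min |
| north | 5.0 × 10⁻⁴ M | 0.23 µM | 20 °C |  | 8.0 min |
| south-east | 5.0 × 10⁻⁴ M | 0.23 µM | 60 °C |  | 8.0 min |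

| run | time / min | target / % |
|---|---|---|
| alpha | 4.00 | 89.4 |
| alpha | 8.00 | 90.0 |
| alpha | 12.0 | 91.7 |
| alpha | 15.0 | 88.1 |
| theta | 0.500 | 86.2 |
| theta | 1.00 | 85.2 |
| theta | 2.00 | 85.5 |
| theta | 6.00 | 86.4 |
| zeta | 4.00 | 70.8 |
| zeta | 8.00 | 70.5 |
| zeta | 12.0 | 69.9 |
| zeta | 15.0 | 70.4 |

(each reading ± 1 percentage point)

- a species is counted by the starting material in it: one side product counts as two
- the analysis behind the earlier runs scatters by 1 percentage point, standard deviation
- steps thought possible: free enzyme -> unfolded enzyme; starting material + free enzyme -> target + free enzyme; starting material + target -> side product; starting material + free enzyme -> spent catalyst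

* the flask that comes out highest in amount of target, in percent of the starting material charged, or "all alike" when all lie within 1.5 percentage points (east / north / south-east / all alike)
* target at the end, in percent of the starting material charged, east
* target at the end, in percent of the starting material charged, north
* target at the end, in percent of the starting material charged, south-east

We count rounds. Our number is the turnovers asked, 2170 for each new flask, which is the starting material charged divided by the free enzyme charged. At alpha's lower bound on the rate, that count takes 6.22 min, less than the 8.0 min allowed, so at 30 °C the making step has the time it needs.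

What then holds the target down? The making step runs with free enzyme, while the step from starting material and target to side product needs no enzyme and goes with the target present. At one temperature, a flask asking more turnovers should therefore lose a larger share. As read, alpha asks 1560 and zeta 3260, a factor of 2.09. Zeta stands near 70.4 %, so its shortfall is 2.90 times alpha's. An enzyme stopping after a fixed count does not fit these two runs, since zeta's target amounts to 2295 rounds per enzyme against alpha's 1401.

A straight line between these two runs puts 2170 turnovers at about 82.8 % at 30 °C. Theta, at 52 °C, loses 2.21 times as much per turnover as alpha. We therefore place north above that figure, east below it and south-east lower still.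

The forecast also names north, with 85 % for north (70 % to 91 %), 66 % for east (55 % to 74 %) and 46 % for south-east (22 % to 58 %). Its ground differs from ours: “The plateau is therefore set by catalyst loss, not by time.” Its east lies below our 82.8 % by much more than a reading's scatter.

The flasks give 90.2 % in north, 82.4 % in east and 12.7 % in south-east, so north stands highest.

    free enzyme → unfolded enzyme (k = 6.30 × 10⁻⁴ s⁻¹, Ea = 217 kJ mol⁻¹)
    starting material + free enzyme → target + free enzyme, rate k2*[starting material]*[free enzyme]/(1 + ([starting material]/Km2) + ([starting material]/Ksi2)^2) (0.320 mM, 0.0620 mM, k = 7.00 × 10⁶ L mol⁻¹ s⁻¹, Ea = 16.0 kJ mol⁻¹)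
    starting material + target → side product (k = 63.0 L mol⁻¹ s⁻¹, Ea = 44.0 kJ mol⁻¹)
    starting material + free enzyme → spent catalyst (k = 2.00 L mol⁻¹ s⁻¹, Ea = 40.0 kJ mol⁻¹)
    (constants at 40 °C)

In north at 0.387 min, target was being made 13.5 times faster than it was used up. By 8.00 min, with 0 % starting material left, north's target amounted to 1957 of the 2170 turnovers asked. The neighbour flask, north with 0.0020 M of starting material, asks 8700 turnovers. Its target amounts to 2580 of them, which is 29.7 % of its charge, with 70.3 % as side product.

All runs were generated by integration from invented constants.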